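The pyran ring (O1, C2, C3, C4, C4a, C8a) is traced back to a MOM-protected, brominated 2'-hydroxychalcone: C2–C3–C4 is the enone chain after a 1,2-shift of the B-ring aryl from C2 to C3. In one operation, thallium(III) drives this oxidative aryl migration to a β-ketoacetal, and acid then bonds the A-ring phenol oxygen O1 to the acetal carbon C2, closing the pyranone and releasing every MOM ether. The step exploits the electron-rich 2,4-dioxygenated aryl on C3 (a good migrating group) and the phenol oxygen ortho to the C4 carbonyl. Stille prenylation and a ruthenium transfer-hydrogenation cascade with dynamic kinetic resolution then set C3 and C4 (cis, 3R,4R).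

Key step: step 5

Remark: the target SMILES corresponds to the (3R,4R) isomer, in which the 3-aryl group and the 4-hydroxyl are cis on the chroman ring.

Step 1
Reactants: 1 1-(2,6-dihydroxy-4-methoxyphenyl)ethan-1-one
Product: 2 1-[2-hydroxy-4-methoxy-6-(methoxymethoxy)phenyl]ethan-1-one
Conditions: MOMCl (1.1 equiv), K2CO3, acetone, 0 °C to rt
Reagents that add atoms: chloromethyl methyl ether, COCCl
Why: Williamson etherification, in which alkylation of one of the two equivalent phenols leaves the other locked in a hydrogen bond to the ketone, so mono-protection should stop cleanly.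

Step 2
Reactants: 3 4-hydroxy-2-methoxybenzaldehyde
Product: 4 5-bromo-4-hydroxy-2-methoxybenzaldehyde
Conditions: NBS (1.0 equiv), MeCN, 0 °C to rt
Reagents that add atoms: N-bromosuccinimide, O=C1CCC(=O)N1Br
Why: Electrophilic aromatic bromination is directed to C5, ortho to the free phenol and para to the methoxy group, whereas C3 between the two oxygens is hindered.

Step 3
Reactants: 4 5-bromo-4-hydroxy-2-methoxybenzaldehyde
Product: 5 5-bromo-2-methoxy-4-(methoxymethoxy)benzaldehyde
Conditions: MOMCl, K2CO3, acetone, rt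
Reagents that add atoms: chloromethyl methyl ether, COCCl
Why: Williamson etherification of the acidic para-formyl phenol masks it against thallium(III) oxidation and against phenoxide deactivation of the aldehyde in the aldol step.

Step 4
Reactants: 2 1-[2-hydroxy-4-methoxy-6-(methoxymethoxy)phenyl]ethan-1-one; 5 5-bromo-2-methoxy-4-(methoxymethoxy)benzaldehyde
Product: 6 (E)-3-[5-bromo-2-methoxy-4-(methoxymethoxy)phenyl]-1-[2-hydroxy-4-methoxy-6-(methoxymethoxy)phenyl]prop-2-en-1-one
Conditions: KOH (50% aq), EtOH, rt
Reagents that add atoms: none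
Why: Claisen–Schmidt aldol condensation of the methyl ketone enolate with the non-enolisable aldehyde, with E1cB dehydration giving the (E)-enone as the thermodynamic isomer.

Step 5
Reactants: 6 (E)-3-[5-bromo-2-methoxy-4-(methoxymethoxy)phenyl]-1-[2-hydroxy-4-methoxy-6-(methoxymethoxy)phenyl]prop-2-en-1-one
Product: 8 3-(5-bromo-4-hydroxy-2-methoxyphenyl)-5-hydroxy-7-methoxy-4H-chromen-4-one, via β-ketoacetal 7 (not isolated)
Conditions: Tl(NO3)3·3H2O (1.1 equiv), MeOH, rt; then conc. HCl (to ca. 1 M), 60 °C
Reagents that add atoms: none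
Why: Oxythallation of the enone (methanol adds to the benzylic carbon, thallium to the α-carbon) is followed by a 1,2-shift of the aryl group through a phenonium ion with loss of Tl(I), and the resulting oxocarbenium ion is trapped as dimethyl acetal 7; on acidification the 2'-phenol attacks the acetal-derived oxocarbenium carbon, methanol is lost to give the chromen-4-one, and both MOM ethers are methanolysed. The closest known reaction type is the thallium(III) nitrate oxidative rearrangement of 2'-hydroxychalcones, the classical chalcone route to isoflavones. The pyranone ring is closed by O1–C2 bond formation in a 6-exo-trig attack on the oxocarbenium ion, followed by elimination of methanol across C2–C3. No stereocentre persists, since C3 of acetal 7 becomes sp2 in the product. The step needs aryl migration to outrun aurone formation and arene oxidation: the para-alkoxy and ortho-methoxy groups make ring B an excellent migrating group, the only free phenol is deactivated by its hydrogen bond to the carbonyl, and the other phenols are masked as MOM ethers.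

Step 6
Reactants: 8 3-(5-bromo-4-hydroxy-2-methoxyphenyl)-5-hydroxy-7-methoxy-4H-chromen-4-one
Product: 9 5-hydroxy-3-[4-hydroxy-2-methoxy-5-(3-methylbut-2-en-1-yl)phenyl]-7-methoxy-4H-chromen-4-one
Conditions: tributyl(3-methylbut-2-en-1-yl)stannane, Pd(t-Bu3P)2 (5 mol %), CsF, dioxane, 90 °C
Reagents that add atoms: tributyl(3-methylbut-2-en-1-yl)stannane, CCCC[Sn](CCCC)(CCCC)CC=C(C)C
Why: Stille cross-coupling (oxidative addition into the C–Br bond, fluoride-assisted transmetalation of the allylstannane at its α-carbon, reductive elimination) should give the linear prenyl arene under near-neutral conditions that tolerate the free phenols and the base-sensitive chromenone.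

Step 7
Reactants: 9 5-hydroxy-3-[4-hydroxy-2-methoxy-5-(3-methylbut-2-en-1-yl)phenyl]-7-methoxy-4H-chromen-4-one
Product: 11 (3R,4R)-3-[4-hydroxy-2-methoxy-5-(3-methylbut-2-en-1-yl)phenyl]-7-methoxy-3,4-dihydro-2H-chromene-4,5-diol, via isoflavanone 10 (not isolated)
Conditions: RuCl[(R,R)-Ts-DENEB] (3 mol %), HCO2H/Et3N (1:1), EtOAc, 40 °C
Reagents that add atoms: none
Why: Noyori–Ikariya-type asymmetric transfer hydrogenation cascade in which Ru–H conjugate reduction gives isoflavanone 10, C3 epimerises through the enol under the amine buffer (dynamic kinetic resolution), and the (R,R)-catalyst reduces the (3R)-ketone faster with hydride delivered anti to the 3-aryl group, which should set C4 as R and the 3,4-cis relationship while leaving the trisubstituted prenyl alkene untouched.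

Compound list
1 | 1-(2,6-dihydroxy-4-methoxyphenyl)ethan-1-one | CC(=O)c1c(O)cc(OC)cc1O | starting material
2 | 1-[2-hydroxy-4-methoxy-6-(methoxymethoxy)phenyl]ethan-1-one | CC(=O)c1c(O)cc(OC)cc1OCOC | intermediate
3 | 4-hydroxy-2-methoxybenzaldehyde | COc1cc(O)ccc1C=O | starting material
4 | 5-bromo-4-hydroxy-2-methoxybenzaldehyde | COc1cc(O)c(Br)cc1C=O | intermediate
5 | 5-bromo-2-methoxy-4-(methoxymethoxy)benzaldehyde | COCOc1cc(OC)c(C=O)cc1Br | intermediate
6 | (E)-3-[5-bromo-2-methoxy-4-(methoxymethoxy)phenyl]-1-[2-hydroxy-4-methoxy-6-(methoxymethoxy)phenyl]prop-2-en-1-one | COCOc1cc(OC)c(/C=C/C(=O)c2c(O)cc(OC)cc2OCOC)cc1Br | intermediate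
7 | 2-[5-bromo-2-methoxy-4-(methoxymethoxy)phenyl]-1-[2-hydroxy-4-methoxy-6-(methoxymethoxy)phenyl]-3,3-dimethoxypropan-1-one (racemic, not isolated) | COCOc1cc(OC)c(C(C(OC)OC)C(=O)c2c(O)cc(OC)cc2OCOC)cc1Br | intermediate
8 | 3-(5-bromo-4-hydroxy-2-methoxyphenyl)-5-hydroxy-7-methoxy-4H-chromen-4-one | COc1cc(O)c2c(c1)occ(-c1cc(Br)c(O)cc1OC)c2=O | intermediate
9 | 5-hydroxy-3-[4-hydroxy-2-methoxy-5-(3-methylbut-2-en-1-yl)phenyl]-7-methoxy-4H-chromen-4-one | COc1cc(O)c2c(c1)occ(-c1cc(CC=C(C)C)c(O)cc1OC)c2=O | intermediate
10 | 5-hydroxy-3-[4-hydroxy-2-methoxy-5-(3-methylbut-2-en-1-yl)phenyl]-7-methoxy-2,3-dihydro-4H-chromen-4-one (racemic, C3 epimerising, not isolated) | COc1cc(O)c2c(c1)OCC(c1cc(CC=C(C)C)c(O)cc1OC)C2=O | intermediate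
11 | (3R,4R)-3-[4-hydroxy-2-methoxy-5-(3-methylbut-2-en-1-yl)phenyl]-7-methoxy-3,4-dihydro-2H-chromene-4,5-diol | COc1cc(O)c2c(c1)OC[C@@H](c1cc(CC=C(C)C)c(O)cc1OC)[C@H]2O | target

Total step count: 7
Longest linear sequence: 6 steps (3 → 4 → 5 → 6 → 8 → 9 → 11, steps 2 to 7)

Steps most likely to fail

Step 5. The free 2'-phenol may attack the thallated enone to give an aurone, the MOM ethers may be lost early with oxidation of the freed phenols, or the A ring may be thallated instead of the aryl group migrating. The fallback sets out from 6 and comes back at 8. The remaining phenol is capped (NaH, MOMCl, DMF) to give the fully MOM-protected chalcone (E)-3-[5-bromo-2-methoxy-4-(methoxymethoxy)phenyl]-1-[4-methoxy-2,6-bis(methoxymethoxy)phenyl]prop-2-en-1-one F1. Weitz–Scheffer epoxidation (H2O2, NaOH, MeOH) should give the racemic trans-epoxy ketone F2. BF3·OEt2 in CH2Cl2 at low temperature should open the epoxide at the B-ring benzylic carbon, and a Meinwald-type 1,2-acyl shift should give the α-formyl deoxybenzoin F3. Methanolic HCl then removes the MOM groups and cyclodehydrates F3 to 8.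

Step 6. Oxidative addition into the electron-rich bromophenol may be slow, protodebromination may compete, or the allyl group may be transferred with transposition to the 1,1-dimethylallyl isomer. The fallback sets out from 8 and comes back at 9. Both phenols are acetylated (Ac2O, pyridine, DMAP) to the diacetate F4, an electron-poorer aryl bromide. Suzuki–Miyaura coupling with 3-methylbut-2-enylboronic acid pinacol ester under anhydrous conditions (Pd catalyst with a ligand chosen for α-selective allyl transfer, K3PO4, THF) should give the prenylated diacetate F5. K2CO3 in MeOH at 0 °C then removes the acetates to give 9.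

Step 7. The hydrogen-bonded, electron-rich 5-hydroxy carbonyl may resist Ru–H conjugate and carbonyl reduction so that the cascade stalls, or the product benzylic alcohol may ionise in the formic acid medium. The fallback sets out from 9 and comes back at 11. Both phenols are silylated (TBSOTf, 2,6-lutidine, CH2Cl2) to give the bis-TBS isoflavone F6, whose carbonyl is no longer chelated. The same transfer-hydrogenation cascade should give the bis-TBS cis-isoflavan-4-ol F7. TBAF buffered with AcOH in THF at 0 °C then releases 11.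

Further compounds
F1 | step 5 | (E)-3-[5-bromo-2-methoxy-4-(methoxymethoxy)phenyl]-1-[4-methoxy-2,6-bis(methoxymethoxy)phenyl]prop-2-en-1-one | COCOc1cc(OC)c(/C=C/C(=O)c2c(OCOC)cc(OC)cc2OCOC)cc1Br
F2 | step 5 | trans-{3-[5-bromo-2-methoxy-4-(methoxymethoxy)phenyl]oxiran-2-yl}[4-methoxy-2,6-bis(methoxymethoxy)phenyl]methanone (racemic, one enantiomer drawn) | COCOc1cc(OC)c([C@@H]2O[C@H]2C(=O)c2c(OCOC)cc(OC)cc2OCOC)cc1Br
F3 | step 5 | 2-[5-bromo-2-methoxy-4-(methoxymethoxy)phenyl]-3-[4-methoxy-2,6-bis(methoxymethoxy)phenyl]-3-oxopropanal (racemic) | O=CC(c1cc(Br)c(OCOC)cc1OC)C(=O)c1c(OCOC)cc(OC)cc1OCOC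
F4 | step 6 | 3-(4-acetoxy-5-bromo-2-methoxyphenyl)-7-methoxy-4-oxo-4H-chromen-5-yl acetate | COc1cc(OC(C)=O)c2c(c1)occ(-c1cc(Br)c(OC(C)=O)cc1OC)c2=O
F5 | step 6 | 3-[4-acetoxy-2-methoxy-5-(3-methylbut-2-en-1-yl)phenyl]-7-methoxy-4-oxo-4H-chromen-5-yl acetate | COc1cc(OC(C)=O)c2c(c1)occ(-c1cc(CC=C(C)C)c(OC(C)=O)cc1OC)c2=O
F6 | step 7 | 5-(tert-butyldimethylsilyloxy)-3-[4-(tert-butyldimethylsilyloxy)-2-methoxy-5-(3-methylbut-2-en-1-yl)phenyl]-7-methoxy-4H-chromen-4-one | COc1cc(O[Si](C)(C)C(C)(C)C)c2c(c1)occ(-c1cc(CC=C(C)C)c(O[Si](C)(C)C(C)(C)C)cc1OC)c2=O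
F7 | step 7 | (3R,4R)-5-(tert-butyldimethylsilyloxy)-3-[4-(tert-butyldimethylsilyloxy)-2-methoxy-5-(3-methylbut-2-en-1-yl)phenyl]-7-methoxychroman-4-ol | COc1cc(O[Si](C)(C)C(C)(C)C)c2c(c1)OC[C@@H](c1cc(CC=C(C)C)c(O[Si](C)(C)C(C)(C)C)cc1OC)[C@H]2O
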